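**Plan**
- Retrosynthesis cuts the C7 O–prenyl bond, then the three benzyl ethers, then the O1–C2 bond of ring C together with the C2=C3 unsaturation, which leads back to a 2'-hydroxy-α-methoxychalcone.
- The chalcone is cut at Cα=Cβ (aldol) into O-benzylvanillin and a ring A methoxymethyl ketone, whose aryl–acyl bond is cut to an aryllithium and a Weinreb amide.
- Forward: ring A is oxygenated at the future C8 (formylation, Baeyer–Villiger, methylation) and acylated next to the masked C8a oxygen. Ring B is joined by Claisen–Schmidt condensation, ring C closes last, and the prenyl ether is attached at the end.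
- Enabling feature: the C8a phenol oxygen lies six atoms from the benzylic carbon of ring B (future C2) in an enone whose α-carbon already carries the C3 methoxy group. The C5 oxygen is benzylated, so only O1–C2 can form.
- Stereochemistry: the target has no stereocentre. The chalcone geometry and the C2/C3 centres of the transient flavanone are erased on aromatisation.

Key step: step 8

Remark: flavone numbering (O1, C2 to C8a, primes for ring B) is used throughout; in the open-chain precursors O1 is the 2-hydroxyl of the aryl ketone.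

**Step 1**
Reactants: 1 3,5-bis(benzyloxy)phenol
Product: 2 2,4-bis(benzyloxy)-6-hydroxybenzaldehyde
Conditions: MgCl2, Et3N, (CH2O)n, MeCN, reflux; then 1 M HCl
Reagents that add atoms: paraformaldehyde (as formaldehyde), C=O
Why: Magnesium-mediated ortho-formylation of a phenol (Casnati–Skattebøl) places the formyl group only next to the free hydroxyl, and the two ortho positions of 1 are equivalent, so a single aldehyde should result.

**Step 2**
Reactants: 2 2,4-bis(benzyloxy)-6-hydroxybenzaldehyde
Product: 3 2,4-bis(benzyloxy)-6-(methoxymethoxy)benzaldehyde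
Conditions: NaH, MOMCl, DMF, 0 °C to rt
Reagents that add atoms: chloromethyl methyl ether (MOMCl), COCCl
Why: Williamson-type O-alkylation of the sodium phenoxide masks the chelated hydroxyl as a MOM acetal, which tolerates peracid and base and later directs the metalation.

**Step 3**
Reactants: 3 2,4-bis(benzyloxy)-6-(methoxymethoxy)benzaldehyde
Product: 5 2,4-bis(benzyloxy)-6-(methoxymethoxy)phenol, via aryl formate 4 (not isolated)
Conditions: mCPBA, CH2Cl2, 0 °C to rt; aq. Na2S2O3/NaHCO3 wash; then K2CO3 (cat.), MeOH, rt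
Reagents that add atoms: 3-chloroperoxybenzoic acid (mCPBA), OOC(=O)c1cccc(Cl)c1
Why: Baeyer–Villiger (Dakin-type) oxidation of a 2,4,6-trioxygenated benzaldehyde proceeds with migration of the electron-rich aryl group to give the formate, which base-catalysed methanolysis converts into the phenol.

**Step 4**
Reactants: 5 2,4-bis(benzyloxy)-6-(methoxymethoxy)phenol
Product: 6 1,5-bis(benzyloxy)-2-methoxy-3-(methoxymethoxy)benzene
Conditions: MeI, K2CO3, DMF, rt
Reagents that add atoms: iodomethane, CI
Why: Williamson methylation of the only free phenol fixes the future C8 methoxy group between the MOM-protected oxygen (future O1) and a benzyloxy group (future C7 oxygen).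

**Step 5**
Reactants: 6 1,5-bis(benzyloxy)-2-methoxy-3-(methoxymethoxy)benzene; 7 N,2-dimethoxy-N-methylacetamide
Product: 10 1-[4,6-bis(benzyloxy)-3-methoxy-2-(methoxymethoxy)phenyl]-2-methoxyethan-1-one, via aryllithium 8 (not isolated), via lithium hemiaminal alkoxide 9 (not isolated)
Conditions: n-BuLi, TMEDA, THF, -20 to 0 °C; then 7, -78 °C to rt; then H2O
Reagents that add atoms: none
Why: Directed ortho-metalation should occur at the ring CH between the MOM acetal (the strongest coordinating group present) and the adjacent benzyloxy group, and the aryllithium is acylated once by the Weinreb amide because the chelated adduct 9 collapses only on quench (Weinreb ketone synthesis).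

**Step 6**
Reactants: 10 1-[4,6-bis(benzyloxy)-3-methoxy-2-(methoxymethoxy)phenyl]-2-methoxyethan-1-one
Product: 11 1-[4,6-bis(benzyloxy)-2-hydroxy-3-methoxyphenyl]-2-methoxyethan-1-one
Conditions: HCl (3 M aq.), MeOH, 40 °C
Reagents that add atoms: none
Why: Acid-catalysed acetal exchange with methanol removes the MOM group, helped by the ortho carbonyl, while benzyl ethers, methyl ethers and the α-methoxy ketone are inert under these conditions.

**Step 7**
Reactants: 11 1-[4,6-bis(benzyloxy)-2-hydroxy-3-methoxyphenyl]-2-methoxyethan-1-one; 12 4-(benzyloxy)-3-methoxybenzaldehyde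
Product: 14 (Z)-1-[4,6-bis(benzyloxy)-2-hydroxy-3-methoxyphenyl]-3-[4-(benzyloxy)-3-methoxyphenyl]-2-methoxyprop-2-en-1-one, via aldol adduct 13 (not isolated)
Conditions: KOH (50% aq.), EtOH, rt; then dil. HCl
Reagents that add atoms: none
Why: In this Claisen–Schmidt condensation the ketone can enolise only at the methoxy-bearing CH2, adds to the non-enolisable aldehyde, and E1cB loss of water from 13 should give the thermodynamic enone with the aryl group anti to the acyl group (Z by the sequence rules), held open as its phenoxide in strong base.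

**Step 8**
Reactants: 14 (Z)-1-[4,6-bis(benzyloxy)-2-hydroxy-3-methoxyphenyl]-3-[4-(benzyloxy)-3-methoxyphenyl]-2-methoxyprop-2-en-1-one
Product: 17 5,7-bis(benzyloxy)-2-[4-(benzyloxy)-3-methoxyphenyl]-3,8-dimethoxy-4H-chromen-4-one, via 3-methoxyflavanone 15 (not isolated), via 3-iodo-3-methoxyflavanone 16 (not isolated)
Conditions: I2 (10 mol%), DMSO, 130 °C
Reagents that add atoms: none
Why: The free phenol of 14 (future O1 on C8a) adds in conjugate fashion to the benzylic β-carbon of the α-methoxy enone, a 6-endo-trig oxa-Michael closure that forms O1–C2 and ring C as the 3-methoxyflavanone 15. Iodine then iodinates the enol of 15 at C3 to give 16, which loses HI across C2–C3 to the chromone, and DMSO reoxidises HI to I2 so that the halogen is needed only in catalytic amount. The closest known reaction type is the iodine–DMSO oxidative cyclisation of 2'-hydroxychalcones to flavones, applied here to an α-methoxy member of that class. The two stereocentres formed at C2 and C3 of 15 are transient and both vanish on aromatisation, so no stereocontrol is needed and the alkene geometry of 14 is immaterial. The selectivity required is regiochemical (closure through the oxygen flanked by the C8 methoxy, not the C5 oxygen) and chemical (flavone, not aurone); the first is secured because the C5 oxygen is a benzyl ether and only one phenol is free, the second because the α-carbon already bears OMe, which disfavours 5-exo attack there. Benzyl ethers are used because they tolerate hot I2–DMSO, and any loss of the peri C5 benzyl group by HI after ring closure converges in step 9.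

**Step 9**
Reactants: 17 5,7-bis(benzyloxy)-2-[4-(benzyloxy)-3-methoxyphenyl]-3,8-dimethoxy-4H-chromen-4-one
Product: 18 5,7-dihydroxy-2-(4-hydroxy-3-methoxyphenyl)-3,8-dimethoxy-4H-chromen-4-one
Conditions: H2 (1 atm), 10% Pd/C, THF–MeOH, rt
Reagents that add atoms: none
Why: Catalytic hydrogenolysis cleaves the three benzyl aryl ethers under conditions that leave the chromone C2=C3 bond and the methyl ethers untouched.

**Step 10**
Reactants: 18 5,7-dihydroxy-2-(4-hydroxy-3-methoxyphenyl)-3,8-dimethoxy-4H-chromen-4-one; 19 prenyl bromide (1-bromo-3-methylbut-2-ene)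
Product: 20 5-hydroxy-2-(4-hydroxy-3-methoxyphenyl)-3,8-dimethoxy-7-[(3-methylbut-2-en-1-yl)oxy]-4H-chromen-4-one
Conditions: KHCO3 (1.2 equiv), 19 (1.05 equiv), DMF, 40 °C
Reagents that add atoms: none
Why: Williamson O-alkylation governed by acidity: the 7-hydroxyl, para to the C4 carbonyl, is a vinylogous carboxylic acid and should be the only phenol ionised by hydrogen carbonate, whereas the guaiacol-type 4'-hydroxyl is less acidic and the 5-hydroxyl is locked in a hydrogen bond to the carbonyl.

**Compound list**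
1 | 3,5-bis(benzyloxy)phenol | Oc1cc(OCc2ccccc2)cc(OCc2ccccc2)c1 | starting material
2 | 2,4-bis(benzyloxy)-6-hydroxybenzaldehyde | O=Cc1c(O)cc(OCc2ccccc2)cc1OCc1ccccc1 | intermediate
3 | 2,4-bis(benzyloxy)-6-(methoxymethoxy)benzaldehyde | COCOc1cc(OCc2ccccc2)cc(OCc2ccccc2)c1C=O | intermediate
4 | 2,4-bis(benzyloxy)-6-(methoxymethoxy)phenyl formate | O=COc1c(OCOC)cc(OCc2ccccc2)cc1OCc1ccccc1 | intermediate (not isolated)
5 | 2,4-bis(benzyloxy)-6-(methoxymethoxy)phenol | COCOc1cc(OCc2ccccc2)cc(OCc2ccccc2)c1O | intermediate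
6 | 1,5-bis(benzyloxy)-2-methoxy-3-(methoxymethoxy)benzene | COCOc1cc(OCc2ccccc2)cc(OCc2ccccc2)c1OC | intermediate
7 | N,2-dimethoxy-N-methylacetamide | COCC(=O)N(C)OC | starting material
8 | [2,4-bis(benzyloxy)-5-methoxy-6-(methoxymethoxy)phenyl]lithium | [Li]c1c(OCOC)c(OC)c(OCc2ccccc2)cc1OCc1ccccc1 | intermediate (not isolated)
9 | lithium 1-[4,6-bis(benzyloxy)-3-methoxy-2-(methoxymethoxy)phenyl]-2-methoxy-1-[methoxy(methyl)amino]ethan-1-olate (racemic) | COCC(O[Li])(N(C)OC)c1c(OCOC)c(OC)c(OCc2ccccc2)cc1OCc1ccccc1 | intermediate (not isolated)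
10 | 1-[4,6-bis(benzyloxy)-3-methoxy-2-(methoxymethoxy)phenyl]-2-methoxyethan-1-one | COCC(=O)c1c(OCOC)c(OC)c(OCc2ccccc2)cc1OCc1ccccc1 | intermediate
11 | 1-[4,6-bis(benzyloxy)-2-hydroxy-3-methoxyphenyl]-2-methoxyethan-1-one | COCC(=O)c1c(O)c(OC)c(OCc2ccccc2)cc1OCc1ccccc1 | intermediate
12 | 4-(benzyloxy)-3-methoxybenzaldehyde (O-benzylvanillin) | COc1cc(C=O)ccc1OCc1ccccc1 | starting material
13 | 1-[4,6-bis(benzyloxy)-2-hydroxy-3-methoxyphenyl]-3-[4-(benzyloxy)-3-methoxyphenyl]-3-hydroxy-2-methoxypropan-1-one (racemic mixture of diastereomers) | COc1cc(C(O)C(OC)C(=O)c2c(O)c(OC)c(OCc3ccccc3)cc2OCc2ccccc2)ccc1OCc1ccccc1 | intermediate (not isolated)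
14 | (Z)-1-[4,6-bis(benzyloxy)-2-hydroxy-3-methoxyphenyl]-3-[4-(benzyloxy)-3-methoxyphenyl]-2-methoxyprop-2-en-1-one | COc1cc(/C=C(\OC)C(=O)c2c(O)c(OC)c(OCc3ccccc3)cc2OCc2ccccc2)ccc1OCc1ccccc1 | intermediate (precursor of the key step)
15 | 5,7-bis(benzyloxy)-2-[4-(benzyloxy)-3-methoxyphenyl]-3,8-dimethoxychroman-4-one (racemic mixture of C2/C3 diastereomers) | COc1cc(C2Oc3c(OC)c(OCc4ccccc4)cc(OCc4ccccc4)c3C(=O)C2OC)ccc1OCc1ccccc1 | intermediate (not isolated)
16 | 5,7-bis(benzyloxy)-2-[4-(benzyloxy)-3-methoxyphenyl]-3-iodo-3,8-dimethoxychroman-4-one (racemic mixture of diastereomers) | COc1cc(C2Oc3c(OC)c(OCc4ccccc4)cc(OCc4ccccc4)c3C(=O)C2(I)OC)ccc1OCc1ccccc1 | intermediate (not isolated)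
17 | 5,7-bis(benzyloxy)-2-[4-(benzyloxy)-3-methoxyphenyl]-3,8-dimethoxy-4H-chromen-4-one | COc1cc(-c2oc3c(OC)c(OCc4ccccc4)cc(OCc4ccccc4)c3c(=O)c2OC)ccc1OCc1ccccc1 | intermediate (product of the key step)
18 | 5,7-dihydroxy-2-(4-hydroxy-3-methoxyphenyl)-3,8-dimethoxy-4H-chromen-4-one | COc1cc(-c2oc3c(OC)c(O)cc(O)c3c(=O)c2OC)ccc1O | intermediate
19 | prenyl bromide (1-bromo-3-methylbut-2-ene) | CC(C)=CCBr | starting material
20 | 5,4'-dihydroxy-3,8,3'-trimethoxy-7-prenyloxyflavone | COc1cc(-c2oc3c(OC)c(OCC=C(C)C)cc(O)c3c(=O)c2OC)ccc1O | target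

**Step count**
Total: 10 steps. Longest linear sequence: 10 steps (1 to 20); 7, 12 and 19 are purchased and enter at steps 5, 7 and 10.

**Steps most likely to fail**

Step 5. Metalation may occur at the ring CH between the two benzyloxy groups, or at a benzylic CH2 followed by [1,2]-Wittig rearrangement, instead of next to the MOM acetal. The hindered aryllithium may also deprotonate the amide instead of adding to it. The fallback sets out from 6 and returns at 11. The MOM group is removed first (HCl, MeOH) to give 3,5-bis(benzyloxy)-2-methoxyphenol F1. Magnesium-mediated ortho-formylation (MgCl2, Et3N, (CH2O)n, MeCN, reflux), for which only one ortho position is open, should give 4,6-bis(benzyloxy)-2-hydroxy-3-methoxybenzaldehyde F2. Addition of MeOCH2MgCl (2.5 equiv, THF, -30 °C) should give racemic 1-[4,6-bis(benzyloxy)-2-hydroxy-3-methoxyphenyl]-2-methoxyethan-1-ol F3, and benzylic oxidation with MnO2 in CH2Cl2 leads to ketone 11. The acyl carbon is thus placed by phenol-directed electrophilic substitution and not by deprotonation.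

Step 10. Alkylation may spread to the 4'-oxygen (giving the bis-ether) or to C6, or stall if hydrogen carbonate ionises the 7-hydroxyl too little. The fallback sets out from 18 and returns at 20, and selects the site by acyl transfer instead of acidity. Peracetylation (Ac2O, pyridine, DMAP, 50 °C) should give 5,7-diacetoxy-2-(4-acetoxy-3-methoxyphenyl)-3,8-dimethoxy-4H-chromen-4-one F4. Thiophenol and imidazole in NMP at 0 °C, known to cleave the 7-acetate of flavone peracetates selectively, should give 5-acetoxy-2-(4-acetoxy-3-methoxyphenyl)-7-hydroxy-3,8-dimethoxy-4H-chromen-4-one F5. Mitsunobu etherification with 3-methylbut-2-en-1-ol (PPh3, DIAD, THF, 0 °C), which avoids base-induced acetyl migration, should give 5-acetoxy-2-(4-acetoxy-3-methoxyphenyl)-3,8-dimethoxy-7-[(3-methylbut-2-en-1-yl)oxy]-4H-chromen-4-one F6. Methanolysis (K2CO3, MeOH, rt) then gives 20.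

Step 7. Enolisation of the doubly ortho-substituted ketone as its phenoxide may be slow, the aldol addition may revert, and the aldehyde may be consumed by Cannizzaro disproportionation during long exposure to KOH. The fallback sets out from 10 and returns at 14, replacing the equilibrium condensation by a directed aldol on the non-phenolic ketone. Enolisation with LiN(SiMe3)2 (THF, -78 °C) and addition of 12 should give 1-[4,6-bis(benzyloxy)-3-methoxy-2-(methoxymethoxy)phenyl]-3-[4-(benzyloxy)-3-methoxyphenyl]-3-hydroxy-2-methoxypropan-1-one F7 as a diastereomer mixture. Mesylation (MsCl, Et3N, CH2Cl2, 0 °C) gives the corresponding 3-methanesulfonate F8, and DBU at rt should eliminate it to (Z)-1-[4,6-bis(benzyloxy)-3-methoxy-2-(methoxymethoxy)phenyl]-3-[4-(benzyloxy)-3-methoxyphenyl]-2-methoxyprop-2-en-1-one F9. Removal of the MOM group (HCl, MeOH, 40 °C) gives 14; any flavanone 15 formed under the acid lies on the path of step 8.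

**Further compounds**
F1 | step 5 | 3,5-bis(benzyloxy)-2-methoxyphenol | COc1c(O)cc(OCc2ccccc2)cc1OCc1ccccc1
F2 | step 5 | 4,6-bis(benzyloxy)-2-hydroxy-3-methoxybenzaldehyde | COc1c(O)c(C=O)c(OCc2ccccc2)cc1OCc1ccccc1
F3 | step 5 | 1-[4,6-bis(benzyloxy)-2-hydroxy-3-methoxyphenyl]-2-methoxyethan-1-ol (racemic) | COCC(O)c1c(O)c(OC)c(OCc2ccccc2)cc1OCc1ccccc1
F4 | step 10 | 5,7-diacetoxy-2-(4-acetoxy-3-methoxyphenyl)-3,8-dimethoxy-4H-chromen-4-one | COc1cc(-c2oc3c(OC)c(OC(C)=O)cc(OC(C)=O)c3c(=O)c2OC)ccc1OC(C)=O
F5 | step 10 | 5-acetoxy-2-(4-acetoxy-3-methoxyphenyl)-7-hydroxy-3,8-dimethoxy-4H-chromen-4-one | COc1cc(-c2oc3c(OC)c(O)cc(OC(C)=O)c3c(=O)c2OC)ccc1OC(C)=O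
F6 | step 10 | 5-acetoxy-2-(4-acetoxy-3-methoxyphenyl)-3,8-dimethoxy-7-[(3-methylbut-2-en-1-yl)oxy]-4H-chromen-4-one | COc1cc(-c2oc3c(OC)c(OCC=C(C)C)cc(OC(C)=O)c3c(=O)c2OC)ccc1OC(C)=O
F7 | step 7 | 1-[4,6-bis(benzyloxy)-3-methoxy-2-(methoxymethoxy)phenyl]-3-[4-(benzyloxy)-3-methoxyphenyl]-3-hydroxy-2-methoxypropan-1-one (racemic mixture of diastereomers) | COc1cc(C(O)C(OC)C(=O)c2c(OCOC)c(OC)c(OCc3ccccc3)cc2OCc2ccccc2)ccc1OCc1ccccc1
F8 | step 7 | 3-[4,6-bis(benzyloxy)-3-methoxy-2-(methoxymethoxy)phenyl]-1-[4-(benzyloxy)-3-methoxyphenyl]-2-methoxy-3-oxopropyl methanesulfonate (racemic mixture of diastereomers) | COc1cc(C(OS(C)(=O)=O)C(OC)C(=O)c2c(OCOC)c(OC)c(OCc3ccccc3)cc2OCc2ccccc2)ccc1OCc1ccccc1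
F9 | step 7 | (Z)-1-[4,6-bis(benzyloxy)-3-methoxy-2-(methoxymethoxy)phenyl]-3-[4-(benzyloxy)-3-methoxyphenyl]-2-methoxyprop-2-en-1-one | COc1cc(/C=C(\OC)C(=O)c2c(OCOC)c(OC)c(OCc3ccccc3)cc2OCc2ccccc2)ccc1OCc1ccccc1
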